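The numbers in the tables stem from a simulated flask with made-up constants, and the scatter is random.

82.0 µM is the catalyst we expect to work in the flask: the 100 µM of free catalyst charged, less 18 µM of impurity if each impurity takes one catalyst. We call this difference live catalyst.

common to all: free catalyst 0.5 mol%; impurity 18 µM

| charge | substrate | remark |
|---|---|---|
| north-west | 0.028 M | run made earlier |
| east | 0.044 M | run made earlier |
| flask | 0.020 M |  |

| run | time / s | product / % | substrate / % |
|---|---|---|---|
| north-west | 25.0 | 64.7 | 35.1 |
| north-west | 50.0 | 89.5 | 11.1 |
| north-west | 80.0 | 95.7 | 3.9 |
| north-west | 120 | 97.9 | 0.9 |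
| east | 25.0 | 76.5 | 24.7 |
| east | 50.0 | 93.4 | 7.0 |
| east | 80.0 | 95.5 | 3.5 |
| east | 120 | 100.6 | 0 |

(standard deviation of a reading: 1 percentage point)

1. factor on the rate of making product when 10 % of the substrate are converted if free catalyst is charged twice over
2. factor on the rate when 10 % of the substrate are converted if free catalyst is charged at 2.5 mol% instead



One thing looks contradictory. From north-west to east, live catalyst goes from 122 µM to 202 µM, a factor of 1.66. Yet the pseudo-first-order constant read at 25.0 s goes from 0.0419 s⁻¹ to 0.0559 s⁻¹, a factor of 1.33.

But east also holds 1.57 times the substrate, so two settings moved together. Per live catalyst the constant is 1.24 times lower in east, but we do not read this as a fractional order in catalyst, since the two runs differ in more than catalyst: at that reading [product] stands at 0.0181 M in north-west and 0.0337 M in east.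

The question holds [substrate] and conversion fixed, so we solve the two ends. A charge equal to the impurity gives no live catalyst, and a charge far above it gives nearly the charge. Joining them, we take the rate as proportional to live catalyst, which makes the doubled charge worth 2.22.

The forecast differs from our reckoning: it gives 1.5 and 2.45, holding that “the order is about 0.5, which suggests a dimer resting state with active monomer”.

    substrate + free catalyst ⇌ catalyst intermediate A (K = 530 M⁻¹, k = 710 M⁻¹ s⁻¹)
    catalyst intermediate A → catalyst intermediate B (k = 26.0 s⁻¹)
    catalyst intermediate B ⇌ free catalyst + product (K = 0.0270 M, k = 260 s⁻¹)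
    free catalyst + impurity → spent catalyst (k = 1.90 × 10⁶ M⁻¹ s⁻¹)

The simulation gives 2.22 for the doubled charge. In the flask at 0.300 min, impurity stands at 0 % of its charge and spent catalyst at 18.0 % of the catalyst charged, which matches 18 µM out of 100 µM. At 2.5 mol%, live catalyst is 482 µM against 82.0 µM, a factor of 5.88, and the simulation gives 5.88.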